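**Retrosynthetic overview**
- Target ⇐ dehydration (C2=C3) and MOM removal from a 5,7-bis-MOM 3-hydroxyisoflavanone.
- Key disconnection C3–C4: intramolecular NHC-catalysed crossed benzoin of an aryloxy keto-aldehyde. The formyl carbon reacts as an acyl anion (Breslow intermediate) and attacks the tethered aryl-ketone carbonyl. This closes the pyranone ring, the only ring formed; the A and B rings are bought as arenes.
- Keto-aldehyde ⇐ salicylaldehyde + 2-bromo-1-(3,4,5-trimethoxyphenyl)ethanone (O1–C2 bond, Williamson).
- Salicylaldehyde ⇐ ortho-formylation of a C2-symmetric phenol, so the 6-OMe/8-OMe question cannot arise ⇐ 2-methoxyresorcinol by MOM protection and sterically controlled C–H borylation/oxidation.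

Assumption: the target has no stereocentre, so "single enantiomer" is read as the single constitutional isomer (6-methoxy, not 8-methoxy). The only stereocentre on the route (C3 of the benzoin adduct) is formed racemic and erased in the last step.

**Route**

Step 1
Reactants: 1 2-methoxyresorcinol (2-methoxybenzene-1,3-diol)
Product: 2 2-methoxy-1,3-bis(methoxymethoxy)benzene
Conditions: NaH (2.4 equiv), MOMCl (2.4 equiv), DMF, 0 °C → rt
Reagents that add atoms: chloromethyl methyl ether (MOMCl), COCCl
Why: Williamson-type O-alkylation of both phenoxides (MOM protection) gives acetals that survive the later basic, organometallic and NHC steps and fall off in acid at the end.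

Step 2
Reactants: 2 2-methoxy-1,3-bis(methoxymethoxy)benzene
Product: 4 4-methoxy-3,5-bis(methoxymethoxy)phenol, via aryl pinacol boronate 3 (not isolated)
Conditions: [Ir(OMe)(cod)]2 (1.5 mol %), dtbpy (3 mol %), B2pin2 (0.55 equiv), THF, 80 °C; then 30% aq H2O2, aq NaOH, 0 °C; NH4Cl work-up
Reagents that add atoms: hydrogen peroxide, OO (phenolic oxygen of 4); bis(pinacolato)diboron, CC1(C)OB(OC1(C)C)B1OC(C)(C)C(C)(C)O1 (Bpin group of 3 only)
Why: Sterically controlled Ir-catalysed aromatic C–H borylation attacks only C5, the one C–H with no ortho substituent, and basic peroxide oxidation of the C–B bond gives the C2-symmetric phenol in one pot.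

Step 3
Reactants: 4 4-methoxy-3,5-bis(methoxymethoxy)phenol
Product: 5 2-hydroxy-5-methoxy-4,6-bis(methoxymethoxy)benzaldehyde
Conditions: MgCl2 (2 equiv), Et3N (4 equiv), (CH2O)n (6 equiv), MeCN, 80 °C; cold aq citric acid work-up
Reagents that add atoms: paraformaldehyde (reacts as formaldehyde), C=O
Why: Magnesium-phenoxide-directed ortho-formylation (Casnati–Skattebøl) is ortho-specific and non-acidic, so the MOM groups survive, and the two ortho positions are equivalent, so only one aldehyde can form.

Step 4
Reactants: 5 2-hydroxy-5-methoxy-4,6-bis(methoxymethoxy)benzaldehyde; 6 2-bromo-1-(3,4,5-trimethoxyphenyl)ethan-1-one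
Product: 7 3-methoxy-2,4-bis(methoxymethoxy)-6-[2-oxo-2-(3,4,5-trimethoxyphenyl)ethoxy]benzaldehyde
Conditions: K2CO3 (1.5 equiv), DMF, 0 °C → rt
Reagents that add atoms: none
Why: Williamson etherification (SN2 of the only free phenoxide on the α-bromoketone) is run at or below room temperature so the keto-aldehyde does not go on to the Rap–Stoermer aldol (2-aroylbenzofuran).

Step 5
Reactants: 7 3-methoxy-2,4-bis(methoxymethoxy)-6-[2-oxo-2-(3,4,5-trimethoxyphenyl)ethoxy]benzaldehyde
Product: 8 rac-3-hydroxy-6-methoxy-5,7-bis(methoxymethoxy)-3-(3,4,5-trimethoxyphenyl)chroman-4-one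
Conditions: 2-(pentafluorophenyl)-6,7-dihydro-5H-pyrrolo[2,1-c][1,2,4]triazol-2-ium tetrafluoroborate (20 mol %), Et3N (20 mol %), toluene, 40 °C, Ar
Reagents that add atoms: none
Why: NHC-catalysed intramolecular crossed aldehyde–ketone benzoin: the carbene turns the formyl carbon into an acyl anion (Breslow intermediate) that adds 6-exo to the tethered ketone carbonyl, forming the C3–C4 bond and the pyranone ring, the small acidic N-C6F5 triazolium with a weak amine base being chosen to keep ketone enolisation (aldol) slow; the new C3 carbinol centre is racemic (achiral catalyst) and is erased in step 6.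

Step 6
Reactants: 8 rac-3-hydroxy-6-methoxy-5,7-bis(methoxymethoxy)-3-(3,4,5-trimethoxyphenyl)chroman-4-one
Product: 10 5,7-dihydroxy-6-methoxy-3-(3,4,5-trimethoxyphenyl)-4H-chromen-4-one, via bis-MOM isoflavone 9 (not isolated)
Conditions: Burgess reagent (2 equiv), THF, 55 °C; then MeOH, conc. HCl (to ca. 2 M), 50 °C
Reagents that add atoms: none
Why: Burgess syn-elimination (Ei) of the tertiary alcohol can only take a C2 hydrogen and so gives the chromone C2=C3 bond, after which acid-catalysed acetal cleavage in methanol removes both MOM groups without touching the aryl methyl ethers or the 6-OMe/8-OMe regiochemistry (no strong base or HI, so no Wessely–Moser-type isomerisation); the C3 stereocentre is destroyed here.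

**Compound list**
1 | 2-methoxyresorcinol (2-methoxybenzene-1,3-diol) | COc1c(O)cccc1O | starting material
2 | 2-methoxy-1,3-bis(methoxymethoxy)benzene | COCOc1cccc(OCOC)c1OC | intermediate
3 | 2-[4-methoxy-3,5-bis(methoxymethoxy)phenyl]-4,4,5,5-tetramethyl-1,3,2-dioxaborolane (aryl pinacol boronate, not isolated) | COCOc1cc(B2OC(C)(C)C(C)(C)O2)cc(OCOC)c1OC | intermediate
4 | 4-methoxy-3,5-bis(methoxymethoxy)phenol | COCOc1cc(O)cc(OCOC)c1OC | intermediate
5 | 2-hydroxy-5-methoxy-4,6-bis(methoxymethoxy)benzaldehyde | O=Cc1c(O)cc(OCOC)c(OC)c1OCOC | intermediate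
6 | 2-bromo-1-(3,4,5-trimethoxyphenyl)ethan-1-one | COc1cc(C(=O)CBr)cc(OC)c1OC | starting material
7 | 3-methoxy-2,4-bis(methoxymethoxy)-6-[2-oxo-2-(3,4,5-trimethoxyphenyl)ethoxy]benzaldehyde | O=Cc1c(OCC(=O)c2cc(OC)c(OC)c(OC)c2)cc(OCOC)c(OC)c1OCOC | intermediate
8 | rac-3-hydroxy-6-methoxy-5,7-bis(methoxymethoxy)-3-(3,4,5-trimethoxyphenyl)chroman-4-one (racemic at C3) | O=C1c2c(OCOC)c(OC)c(OCOC)cc2OCC1(O)c1cc(OC)c(OC)c(OC)c1 | intermediate
9 | 6-methoxy-5,7-bis(methoxymethoxy)-3-(3,4,5-trimethoxyphenyl)-4H-chromen-4-one (bis-MOM isoflavone, not isolated) | COCOc1cc2occ(-c3cc(OC)c(OC)c(OC)c3)c(=O)c2c(OCOC)c1OC | intermediate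
10 | 5,7-dihydroxy-6-methoxy-3-(3,4,5-trimethoxyphenyl)-4H-chromen-4-one (achiral) | COc1cc(-c2coc3cc(O)c(OC)c(O)c3c2=O)cc(OC)c1OC | target

**Totals**
Total step count: 6. Longest linear sequence: 6 steps (1 → 2 → 4 → 5 → 7 → 8 → 10); bromoketone 6 is purchased.

**Three steps most likely to fail, with fallbacks**

Step 5 (benzoin cyclisation). The aldehyde is electron-rich and flanked by two ortho oxygens, so carbene addition may be slow, and the base-induced aldol to a 2-aroylbenzofuran competes. Fallback: give up the ring-closing C3–C4 bond and set out from salicylaldehyde 5. Addition of 3,4,5-trimethoxybenzylmagnesium chloride (2.5 equiv, THF, 0 °C) gives the carbinol rac-2-[1-hydroxy-2-(3,4,5-trimethoxyphenyl)ethyl]-4-methoxy-3,5-bis(methoxymethoxy)phenol F1. MnO2 (CH2Cl2, rt) oxidises it to the deoxybenzoin 1-[2-hydroxy-5-methoxy-4,6-bis(methoxymethoxy)phenyl]-2-(3,4,5-trimethoxyphenyl)ethan-1-one F2. DMF-DMA (toluene, 90 °C) then supplies C2 and closes the pyrone. The fallback returns to the route at bis-MOM isoflavone 9, which needs only the HCl/MeOH stage of step 6.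

Step 6 (dehydration/deprotection). The sulfamate of an α-keto tertiary benzylic alcohol may ionise and rearrange (α-ketol or semipinacol shift) instead of eliminating. Fallback: replace dehydration by deoxygenation followed by dehydrogenation, setting out from 8. SmI2 (2.5 equiv, THF/MeOH, −78 °C) cleaves the α-C–OH bond to give the isoflavanone rac-6-methoxy-5,7-bis(methoxymethoxy)-3-(3,4,5-trimethoxyphenyl)chroman-4-one F3. DDQ (dioxane, 90 °C) dehydrogenates C2–C3. The fallback returns at 9, which is then deprotected with HCl/MeOH as in step 6.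

Step 3 (ortho-formylation). The site is hindered, and the electron-rich phenol is oxidation-prone and may over-react with formaldehyde. Fallback: halogenation/metalation instead of electrophilic formylation, setting out from phenol 4. NBS (1.0 equiv, CH2Cl2, −40 °C) gives 2-bromo-4-methoxy-3,5-bis(methoxymethoxy)phenol F4. n-BuLi (2.2 equiv, THF, −78 °C) forms the O,C-dilithio species by deprotonation and Br–Li exchange, and a DMF quench with mild acidic work-up delivers the aldehyde. The fallback returns at 5.

**Further compounds**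
F1 | step 5 | rac-2-[1-hydroxy-2-(3,4,5-trimethoxyphenyl)ethyl]-4-methoxy-3,5-bis(methoxymethoxy)phenol | COCOc1cc(O)c(C(O)Cc2cc(OC)c(OC)c(OC)c2)c(OCOC)c1OC
F2 | step 5 | 1-[2-hydroxy-5-methoxy-4,6-bis(methoxymethoxy)phenyl]-2-(3,4,5-trimethoxyphenyl)ethan-1-one | COCOc1cc(O)c(C(=O)Cc2cc(OC)c(OC)c(OC)c2)c(OCOC)c1OC
F3 | step 6 | rac-6-methoxy-5,7-bis(methoxymethoxy)-3-(3,4,5-trimethoxyphenyl)chroman-4-one | COCOc1cc2OCC(c3cc(OC)c(OC)c(OC)c3)C(=O)c2c(OCOC)c1OC
F4 | step 3 | 2-bromo-4-methoxy-3,5-bis(methoxymethoxy)phenol | COCOc1cc(O)c(Br)c(OCOC)c1OC
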